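## Structural features

The target is a labdane: a trans-fused decalin (ring A: C1–C5 and C10; ring B: C5–C10) with a gem-dimethyl group on C4 and an angular methyl on C10. C9 carries a two-carbon chain (C11–C12) that ends at C13, the α-carbon of an α,β-unsaturated γ-lactone (a 3-substituted furan-2(5H)-one). Five stereocentres sit on the decalin: the ring-fusion pair C5/C10, C6 next to C5, and the contiguous run C8–C9–C10. The C6 acetoxy group (α) and the C8 methyl (α) are equatorial, the C9 hydroxyl (α) is axial and the C9 side chain (β) is equatorial. C9 is a fully substituted carbinol wedged between the quaternary C10 and the methine C8. The fragile groups are the butenolide (ring opening, γ-deprotonation and conjugate addition under base), the secondary acetate (lost to any hydride reagent) and, in intermediates, the α-ketol at C8/C9 and the β-oxygenated C8 ketone. The real difficulties are four: the absolute configuration of C5/C10 with no resident stereocentre to lean on; the C9 carbinol beside C10; an equatorial C8 methyl, which needs hydrogen to arrive on the β face, syn to the angular methyl; and an oxygen on C6, which has no handle except through the C8 carbonyl. The key step exploits the head-to-tail isoprenoid array C4(Me2)–C5–C10(Me)–C9–C11: rings A and B map onto a geranyl chain whose end is the enol of a β-keto ester, C9 being the enol carbon, C8 the carbonyl and C11 the ester carbon.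

## Logic of the disconnections

**20 to 19.** The acetyl–oxygen bond on C6 is cut first. A secondary acetate cannot pass the hydride reduction of C11, so it is kept out of every earlier intermediate; no protecting group on C6 is then needed anywhere. The forward acylation must take the secondary equatorial hydroxyl and leave the tertiary axial one, and must spare the lactone.

**19 to 16 and 17.** The C12–C13 bond is cut (forward through 18). This separates the base-sensitive lactone, available as 17, from the terpenoid core and reduces the core to a vinyl carbinol. The forward step needs boron on the terminal carbon of a vinyl group attached to a fully substituted carbon, and an sp3–sp2 coupling mild enough for the lactone and tolerant of two free hydroxyls.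

**16 to 15 to 14.** The C11=C12 double bond is cut (one-carbon olefination) and C11 is taken back from aldehyde to ester. C11 is the carboxyl carbon that the key step leaves on C9, so every core carbon except C17 now comes from the cyclisation. The reduction must stop at the aldehyde, and the olefination must outrun base-induced rearrangement of the α-hydroxy aldehyde 15.

**14 to 13 to 12.** The C8–H bond is removed (C8 stereocentre gone), then the C8=C17 bond is cut. This leads back to the C8 ketone supplied by the terminator. Hydrogen must reach C8 from the β face, and the methylenation must not be basic, since 12 is both a β-hydroxy ketone and an α-ketol.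

**12 to 10 to 7.** The C6–O bond is cut (forward through 11) and the C6=C7 unsaturation is removed (forward through 8 and 9). C6 can only be reached through the vinylogous pull of the C8 ketone. This removes the C6 stereocentre and returns ring B to a plain ketone. Boron must add from the α face; enolisation toward C7 only is guaranteed because C9 carries no hydrogen.

**7 to 6.** The C9–O bond is cut. C9 is the doubly activated carbon of a β-keto ester, so the tertiary carbinol is traced to a C–H between two carbonyls. The oxidant must approach from the α face.

**6 to 5.** The C4–C5 and C9–C10 bonds are cut together. Both rings and the C5/C10 pair dissolve into an acyclic, achiral triene, the largest single gain in simplicity. The forward step demands a chiral proton donor that picks one face of the terminal alkene, a chair–chair fold of the chain, and a terminator that captures through carbon without disabling the acid.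

**5 to 4 to 1 and 2.** The enol oxygen–acyl bond is cut, then the C6–C7 bond (forward through 3). 4 is the γ-alkylation product of an acetoacetate with an allylic bromide. The enol ester is added because the free 1,3-dicarbonyl of 4 would chelate the tin of the chiral acid and itself act as an achiral proton source. The forward steps need alkylation at the terminal carbon only and O- rather than C-acylation.

## Other disconnections considered

**Alternative 1:** The cut runs through ring A at C1–C10 and C4–C5. Ring B is a ready-made quinone, 2,6-dimethyl-1,4-benzoquinone A1, and ring A is built by a [4+2] addition of 4-methylpenta-1,3-diene A2 across the methyl-bearing double bond of A1 under a chiral oxazaborolidinium Lewis acid, giving the cis-fused ene-dione A3.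
- In favour: two simple achiral pieces and a convergent key step. The regiochemistry is sound: acid bound to the unhindered carbonyl makes the methyl-bearing carbon electrophilic, and that carbon takes the unsubstituted diene terminus.
- Better than the chosen plan: enantioselective quinone Diels–Alder catalysis of this kind is established, whereas the chosen key step is an extension. A3 already holds oxygen on C6 and C9 and the C17 carbon. Once the 7,8-alkene is reduced, C8 is α to the C9 ketone and its methyl could be set equatorial by equilibration rather than by kinetic hydrogen delivery.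
- Against: A2 carries a cis methyl on its reacting terminus and should be a sluggish diene. The ring fusion is cis, so C5 must be inverted through the C6 enol with no assurance that the trans isomer is preferred. The ring A alkene must be hydrogenated and two carbonyls told apart. The side chain would have to add to the C9 ketone from the β face, syn to the neighbouring angular methyl, to leave the axial 9α-hydroxyl; attack anti to that methyl is the more likely course.
- Comparison: the mechanism is concerted and pericyclic rather than cationic. Step count would be about equal, because what is saved on C6 and C17 is spent on epimerisation, hydrogenation and differentiation. The chosen plan gets the trans fusion and the C9 configuration directly, which decides the matter.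

**Alternative 2:** The cut is at C3–C4, with a latent C4–C7 bond. Ring B and both ring-fusion centres come from a pinane-derived cyclobutyl ketone A4 (an allylated dihydroverbenone). A strong chloride-bearing Lewis acid would open the strained ring to a tertiary C4 cation and a C7–C8 enolate, and the allyl group on C10 would capture the cation, closing ring A and giving the chloro ketone A5.
- Better than the chosen plan: absolute configuration comes from the chiral pool and not from an untested chiral reagent. The trans fusion is fixed beforehand by the anti arrangement of the allyl group and the cyclobutane carbon.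
- Equal to the chosen plan: the fragmentation delivers the C7–C8 enolate regiospecifically, as good a start toward the 6,7-enone as the blocked ketone 7.
- Against: A5 has no carbon on C9. Both the hydroxyl and C11 would have to go onto the more hindered α-carbon of the ketone, beside quaternary C10, against the kinetic preference for C7. The olefin capture ends in a secondary C2 cation, a weak driving force that invites proton loss at C4. The C2 chloride costs a reduction. Making A4 means forging the quaternary C10 by conjugate addition to a β,β-disubstituted enone.
- Comparison: structurally it solves C5/C10 but leaves C9 and C11 unsolved. Mechanistically it is also cationic, but with a poorer terminator. It would be clearly longer.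

**Alternative 3:** The cut is at C8–C9 in ring B. A ring A aldehyde–ketone A6 would be closed by a carbene from a chiral triazolium salt, which turns the C8 aldehyde into an acyl-anion equivalent that adds to the C9 ketone, giving the α-hydroxy ketone A7.
- Better than the chosen plan: A7 would hold the C9 carbinol, the C8 ketone, the C6 oxygen and the C11–C12 chain at once, where the chosen plan needs one oxidation and four further steps for the same features. Conditions are catalytic and near neutral.
- Against: the acceptor ketone sits on quaternary C10 and is hindered on both sides, at the edge of what intramolecular aldehyde–ketone benzoin closures tolerate. The aldehyde has a β-silyloxy group and could eliminate to an enal under the basic carbene conditions. The addition is reversible, so the axial hydroxyl at C9 depends on a match of catalyst and substrate. A6, with C5, C6 and C10 already set, needs a long stereocontrolled synthesis of its own.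
- Comparison: the hard C5/C10 problem is moved out of the key step rather than solved. Fewer steps after the key step, many more before it; longer overall.

Key step: step 3

Remark on numbering: labdane numbering is used throughout (C4 gem-dimethyl, C5/C10 ring fusion, C11 the carbon on C9, C17 the carbon on C8); α is the face opposite the C10 methyl.

Remark on the chiral acid: the (R)-configured naphthol acid is assumed to deliver the (5S,10S) series, by analogy with arene- and oxygen-terminated polyprenoids; if the sense is the reverse, the (S) acid is used and nothing else changes.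

## Route

Step 1
Reactants: 1 methyl acetoacetate; 2 geranyl bromide
Product: 4 methyl (6E)-7,11-dimethyl-3-oxododeca-6,10-dienoate, via acetoacetate dianion 3 (not isolated)
Conditions: NaH, THF, 0 °C; n-BuLi, 0 °C; then 2, 0 °C → rt; aq. HCl quench
Reagents that add atoms: none
Why: Dianion alkylation of an acetoacetate: the more basic terminal carbanion attacks the allylic bromide by SN2 at the γ-carbon, and the E alkene is untouched.

Step 2
Reactants: 4 methyl (6E)-7,11-dimethyl-3-oxododeca-6,10-dienoate
Product: 5 methyl (2E,6E)-3-acetoxy-7,11-dimethyldodeca-2,6,10-trienoate
Conditions: Ac2O, Et3N, DMAP (cat.), CH2Cl2, 0 °C → rt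
Reagents that add atoms: acetic anhydride, CC(=O)OC(C)=O
Why: DMAP-catalysed O-acylation of the amine enolate of a β-keto ester; amine bases favour the E enol ester, and either geometry would serve because C9 equilibrates after the cyclisation.

Step 3
Reactants: 5 methyl (2E,6E)-3-acetoxy-7,11-dimethyldodeca-2,6,10-trienoate
Product: 6 methyl (1R,4aS,8aS)-5,5,8a-trimethyl-2-oxodecahydronaphthalene-1-carboxylate (trans-decalin; C8 ketone, 9β-CO2Me, 5α-H, 10β-CH3)
Conditions: (R)-2'-(2-fluorobenzyloxy)-1,1'-binaphthalen-2-ol (1.2 equiv), SnCl4 (1.1 equiv), toluene, −78 °C, 2 d; aq. NaHCO3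
Reagents that add atoms: none
Why: Proposed new method: the tin-bound naphthol is a strong chiral proton donor that should protonate C3 of the terminal alkene on one face while the C5=C10 alkene attacks C4 (ring A, 6-endo-trig with respect to that alkene) and the enol-ester carbon C9 attacks the developing C10 cation (ring B, 6-endo-trig with respect to C8=C9); the acyloxy-stabilised C8 cation then passes its acetyl group to chloride and leaves the C8 ketone. The closest known reactions are the proton-initiated enantioselective cyclisations of polyprenyl arenes, phenols and silyl ethers by the same tin–naphthol acids and the racemic SnCl4 bicyclisation of 4; an enol ester as terminator under a chiral proton acid has not been shown. C5 and C10 are set relative to each other by anti addition across the E C5=C10 alkene in a chair–chair fold, which gives the trans fusion, and their absolute sense by the face of protonation that the chiral acid selects. C9 is set under thermodynamic control, because the β-keto ester epimerises through its enol to the equatorial 9β ester. The step needs protonation at the terminal and not the internal alkene, which the less hindered isopropylidene end and the productive cascade behind it should favour. It also needs carbon and not oxygen capture of the C10 cation, which the acetyl group on the enol oxygen enforces. Masking the 1,3-dicarbonyl removes the acidic, tin-chelating site that would otherwise strip SnCl4 from the ligand and release an achiral proton.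

Step 4
Reactants: 6 methyl (1R,4aS,8aS)-5,5,8a-trimethyl-2-oxodecahydronaphthalene-1-carboxylate
Product: 7 methyl 9α-hydroxy-4,4,10β-trimethyl-8-oxo-trans-decalin-9β-carboxylate (5α-H; decalin name: methyl (1S,4aS,8aS)-1-hydroxy-5,5,8a-trimethyl-2-oxodecahydronaphthalene-1-carboxylate)
Conditions: dimethyldioxirane (acetone solution), Ni(acac)2 (cat.), CH2Cl2/acetone, 0 °C → rt
Reagents that add atoms: dimethyldioxirane, CC1(C)OO1
Why: Electrophilic α-hydroxylation of a β-keto ester through its nickel enolate; the dioxirane should approach C9 axially from the α face, anti to the C10 methyl, so the hydroxyl becomes 9α and the ester stays equatorial.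

Step 5
Reactants: 7 methyl 9α-hydroxy-4,4,10β-trimethyl-8-oxo-trans-decalin-9β-carboxylate
Product: 10 methyl 9α-hydroxy-4,4,10β-trimethyl-8-oxo-trans-decal-6-ene-9β-carboxylate (5α-H), via bis-silyl enol ether 8 (not isolated), via silylated enone 9 (not isolated)
Conditions: TMSOTf, Et3N, CH2Cl2, 0 °C; aq. NaHCO3 wash; Pd(OAc)2 (1.1 equiv), MeCN, rt; then 1 M HCl, THF, 0 °C
Reagents that add atoms: none
Why: Saegusa–Ito oxidation: with C9 fully substituted the ketone can enolise only toward C7, and the C7 palladium enolate loses a C6 hydrogen to give the 6,7-enone. The tertiary hydroxyl is silylated in passing and freed by the acidic finish.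

Step 6
Reactants: 10 methyl 9α-hydroxy-4,4,10β-trimethyl-8-oxo-trans-decal-6-ene-9β-carboxylate
Product: 12 methyl 6α,9α-dihydroxy-4,4,10β-trimethyl-8-oxo-trans-decalin-9β-carboxylate (5α-H), via boryl ketone 11 (not isolated)
Conditions: CuCl (cat.), NaOt-Bu (cat.), DPEphos (cat.), B2pin2, MeOH, THF, rt; then NaBO3·4H2O, THF/H2O, rt
Reagents that add atoms: sodium perborate, [Na+].[O-]B1OO1
Why: Copper-catalysed conjugate borylation of a cyclic enone, then C–B oxidation with retention. The boryl-copper species should add to C6 from the α face because the β face is blocked by the axial methyls on C4 and C10, which gives the equatorial 6α-hydroxyl.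

Step 7
Reactants: 12 methyl 6α,9α-dihydroxy-4,4,10β-trimethyl-8-oxo-trans-decalin-9β-carboxylate
Product: 13 methyl 6α,9α-dihydroxy-4,4,10β-trimethyl-8-methylidene-trans-decalin-9β-carboxylate (5α-H)
Conditions: Zn, CH2Br2, TiCl4, THF/CH2Cl2, 0 °C → rt
Reagents that add atoms: dibromomethane, BrCBr
Why: Takai–Lombardo methylenation with a non-basic zinc/titanium methylene reagent; a phosphorus ylide would expose the β-hydroxy ketone to elimination and the α-ketol to base. The ester is inert and the hydroxyls are covered by excess reagent.

Step 8
Reactants: 13 methyl 6α,9α-dihydroxy-4,4,10β-trimethyl-8-methylidene-trans-decalin-9β-carboxylate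
Product: 14 methyl 6α,9α-dihydroxy-4,4,8α,10β-tetramethyl-trans-decalin-9β-carboxylate (5α-H, 8β-H)
Conditions: Mn(dpm)3 (cat.), PhSiH3, t-BuOOH, i-PrOH, rt
Reagents that add atoms: none
Why: Metal-hydride hydrogen-atom-transfer hydrogenation (Mukaiyama-type): a manganese hydride adds hydrogen to C17, and the tertiary C8 radical should take its second hydrogen axially from the β face so that the new methyl sits equatorial (8α); the α face is screened by the axial 9α-hydroxyl. Unlike hydrogenation on a metal surface, the outcome should follow product stability.

Step 9
Reactants: 14 methyl 6α,9α-dihydroxy-4,4,8α,10β-tetramethyl-trans-decalin-9β-carboxylate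
Product: 15 6α,9α-dihydroxy-4,4,8α,10β-tetramethyl-trans-decalin-9β-carbaldehyde (5α-H)
Conditions: i-Bu2AlH (excess), CH2Cl2, −78 → −40 °C; aq. potassium sodium tartrate
Reagents that add atoms: none
Why: Partial reduction of an α-hydroxy ester: the neighbouring aluminium alkoxide chelates the tetrahedral intermediate and should hold it at the aldehyde level until work-up.

Step 10
Reactants: 15 6α,9α-dihydroxy-4,4,8α,10β-tetramethyl-trans-decalin-9β-carbaldehyde
Product: 16 9β-ethenyl-4,4,8α,10β-tetramethyl-trans-decalin-6α,9α-diol (5α-H)
Conditions: Ph3PCH3Br, KOt-Bu, THF, 0 °C → rt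
Reagents that add atoms: methyltriphenylphosphonium bromide, C[P+](c1ccccc1)(c1ccccc1)c1ccccc1.[Br-]
Why: Wittig methylenation of a non-enolisable aldehyde; excess ylide covers the two hydroxyls and the low temperature should keep the α-hydroxy aldehyde from rearranging.

Step 11
Reactants: 16 9β-ethenyl-4,4,8α,10β-tetramethyl-trans-decalin-6α,9α-diol; 17 3-bromofuran-2(5H)-one
Product: 19 3-[2-(6α,9α-dihydroxy-4,4,8α,10β-tetramethyl-trans-decalin-9β-yl)ethyl]furan-2(5H)-one (5α-H), via alkylborane 18 (not isolated)
Conditions: 9-BBN (excess), THF, rt → 50 °C; then 17, PdCl2(dppf) (cat.), AsPh3, K3PO4 (aq.), DMF, rt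
Reagents that add atoms: none
Why: Anti-Markovnikov hydroboration puts boron on C12, and the B-alkyl Suzuki–Miyaura coupling with the α-bromo enoate 17 forms C12–C13 and keeps the ring double bond. Phosphate at room temperature is chosen to spare the lactone.

Step 12
Reactants: 19 3-[2-(6α,9α-dihydroxy-4,4,8α,10β-tetramethyl-trans-decalin-9β-yl)ethyl]furan-2(5H)-one
Product: 20 3-[2-(6α-acetoxy-9α-hydroxy-4,4,8α,10β-tetramethyl-trans-decalin-9β-yl)ethyl]furan-2(5H)-one, (5S,6S,8R,9R,10S), the target
Conditions: Ac2O, pyridine, DMAP (cat.), CH2Cl2, 0 °C → rt
Reagents that add atoms: acetic anhydride, CC(=O)OC(C)=O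
Why: DMAP-catalysed acylation: the secondary equatorial 6α-hydroxyl should react, while the tertiary axial 9α-hydroxyl between C8 and C10 should not.

## Compound list

1 | methyl acetoacetate | CC(=O)CC(=O)OC | starting material
2 | geranyl bromide, (2E)-1-bromo-3,7-dimethylocta-2,6-diene | CC(C)=CCC/C(C)=C/CBr | starting material
3 | methyl acetoacetate dianion, sodium lithium salt | [Na+].[Li+].[CH2-]C(=O)[CH-]C(=O)OC | intermediate
4 | methyl (6E)-7,11-dimethyl-3-oxododeca-6,10-dienoate | CC(C)=CCC/C(C)=C/CCC(=O)CC(=O)OC | intermediate
5 | methyl (2E,6E)-3-acetoxy-7,11-dimethyldodeca-2,6,10-trienoate | CC(C)=CCC/C(C)=C/CC/C(OC(C)=O)=C\C(=O)OC | intermediate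
6 | methyl (1R,4aS,8aS)-5,5,8a-trimethyl-2-oxodecahydronaphthalene-1-carboxylate | C1CC(=O)[C@H](C(=O)OC)[C@@]2(C)CCCC(C)(C)[C@H]12 | intermediate
7 | methyl 9α-hydroxy-4,4,10β-trimethyl-8-oxo-trans-decalin-9β-carboxylate | C1CC(=O)[C@](O)(C(=O)OC)[C@@]2(C)CCCC(C)(C)[C@H]12 | intermediate
8 | methyl 4,4,10β-trimethyl-8,9α-bis(trimethylsilyloxy)-trans-decal-7-ene-9β-carboxylate | C1C=C(O[Si](C)(C)C)[C@](O[Si](C)(C)C)(C(=O)OC)[C@@]2(C)CCCC(C)(C)[C@H]12 | intermediate
9 | methyl 4,4,10β-trimethyl-8-oxo-9α-(trimethylsilyloxy)-trans-decal-6-ene-9β-carboxylate | C1=CC(=O)[C@](O[Si](C)(C)C)(C(=O)OC)[C@@]2(C)CCCC(C)(C)[C@H]12 | intermediate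
10 | methyl 9α-hydroxy-4,4,10β-trimethyl-8-oxo-trans-decal-6-ene-9β-carboxylate | C1=CC(=O)[C@](O)(C(=O)OC)[C@@]2(C)CCCC(C)(C)[C@H]12 | intermediate
11 | methyl 9α-hydroxy-4,4,10β-trimethyl-8-oxo-6α-(4,4,5,5-tetramethyl-1,3,2-dioxaborolan-2-yl)-trans-decalin-9β-carboxylate | CC3(C)OB(OC3(C)C)[C@H]1CC(=O)[C@](O)(C(=O)OC)[C@@]2(C)CCCC(C)(C)[C@H]12 | intermediate
12 | methyl 6α,9α-dihydroxy-4,4,10β-trimethyl-8-oxo-trans-decalin-9β-carboxylate | O[C@H]1CC(=O)[C@](O)(C(=O)OC)[C@@]2(C)CCCC(C)(C)[C@H]12 | intermediate
13 | methyl 6α,9α-dihydroxy-4,4,10β-trimethyl-8-methylidene-trans-decalin-9β-carboxylate | O[C@H]1CC(=C)[C@](O)(C(=O)OC)[C@@]2(C)CCCC(C)(C)[C@H]12 | intermediate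
14 | methyl 6α,9α-dihydroxy-4,4,8α,10β-tetramethyl-trans-decalin-9β-carboxylate | O[C@H]1C[C@@H](C)[C@](O)(C(=O)OC)[C@@]2(C)CCCC(C)(C)[C@H]12 | intermediate
15 | 6α,9α-dihydroxy-4,4,8α,10β-tetramethyl-trans-decalin-9β-carbaldehyde | O[C@H]1C[C@@H](C)[C@](O)(C=O)[C@@]2(C)CCCC(C)(C)[C@H]12 | intermediate
16 | 9β-ethenyl-4,4,8α,10β-tetramethyl-trans-decalin-6α,9α-diol | O[C@H]1C[C@@H](C)[C@](O)(C=C)[C@@]2(C)CCCC(C)(C)[C@H]12 | intermediate
17 | 3-bromofuran-2(5H)-one | O=C1OCC=C1Br | starting material
18 | 9β-[2-(9-borabicyclo[3.3.1]nonan-9-yl)ethyl]-4,4,8α,10β-tetramethyl-trans-decalin-6α,9α-diol | O[C@H]1C[C@@H](C)[C@](O)(CCB3C4CCCC3CCC4)[C@@]2(C)CCCC(C)(C)[C@H]12 | intermediate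
19 | 3-[2-(6α,9α-dihydroxy-4,4,8α,10β-tetramethyl-trans-decalin-9β-yl)ethyl]furan-2(5H)-one | O[C@H]1C[C@@H](C)[C@](O)(CCC3=CCOC3=O)[C@@]2(C)CCCC(C)(C)[C@H]12 | intermediate
20 | 3-[2-(6α-acetoxy-9α-hydroxy-4,4,8α,10β-tetramethyl-trans-decalin-9β-yl)ethyl]furan-2(5H)-one, (5S,6S,8R,9R,10S) | CC(=O)O[C@H]1C[C@@H](C)[C@](O)(CCC2=CCOC2=O)[C@@]2(C)CCCC(C)(C)[C@H]12 | target

## Step count and least certain steps

Total: 12 steps. Longest linear sequence: 12 steps (1 and 2 to 20); 17 enters at step 11 as purchased.

**Step 3 (key step).** Two things are most likely to go wrong. The first is erosion of enantioselectivity: the carbonyl groups of 5 may displace the naphthol from tin, or traces of an achiral proton source may start the cascade. The second is premature proton loss from the C10 cation, because an enol ester is a weak π-nucleophile and ring B may not close at −78 °C. Fallback with known chemistry: from 4, SnCl4 in CH2Cl2 at 0 °C → rt closes both rings through the tin chelate of the free β-keto ester and gives 6 in racemic form, that is, together with an equal amount of the mirror-image keto ester F1. The enantiomers are separated by preparative chromatography on a chiral stationary phase, and the route is rejoined at 6.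

**Step 8.** Poor facial selectivity in the hydrogen transfer to the C8 radical is the risk: the β face that must be used lies 1,3-diaxial to the C10 methyl, so delivery from the α face and an axial 8β-methyl are conceivable. Fallback: from 13, hydrogenation over Pd/C under H2 in EtOAc, which should add from the α face, gives the 8β-methyl epimer F2. F2 is then equilibrated at C8 by reversible hydrogen-atom abstraction with (Bu4N)4[W10O32] (cat.) and a diaryl disulfide under 390 nm light in MeCN. The equatorial methyl is strongly preferred, and C5 and C6 already hold their more stable configurations, so the equilibration should converge on 14, where the route is rejoined.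

**Step 11.** Base-induced degradation of 17 (ring opening, γ-deprotonation) may compete with slow transmetalation of the hindered alkylborane, and β-hydride elimination may intervene. Fallback: the lactone is masked as an aromatic silyloxyfuran. 17 with TIPSOTf and Et3N gives 3-bromo-2-(triisopropylsilyloxy)furan F3. The alkylborane 18, made from 16 as before, is coupled with F3 (Pd(OAc)2, SPhos, K3PO4, THF/H2O) to the 3-alkyl-2-(triisopropylsilyloxy)furan F4. Dilute HCl in THF removes the silyl group and protonates C5 of the furan, giving 19, where the route is rejoined.

**Step 7.** Elimination or retro-aldol cleavage of the β-hydroxy ketone under the Lewis-acidic reagent, or sluggish attack at the hindered C8 carbonyl, is the risk. Fallback: boron is carried through the methylenation. From 10, the borylation of step 6 is stopped before oxidation and 11 is isolated. Methylenation of 11 (Ph3P=CH2, THF, 0 °C, or the zinc/titanium reagent) gives the homoallylic boronate F5, which has no β-leaving group. NaBO3·4H2O then gives 13, where the route is rejoined.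

**Step 9.** Over-reduction to the primary alcohol is the risk, if the aluminium hemiacetal collapses before the quench. Fallback: from 14, LiAlH4 in THF reduces the ester fully to the 6α,9α,11-triol F6. The primary hydroxyl is then oxidised selectively with TEMPO (cat.), N-chlorosuccinimide and Bu4NCl in buffered CH2Cl2/water, conditions that spare secondary alcohols and do not cleave 1,2-diols, to return to 15.

## Further compounds

F1 | step 3 | methyl (1S,4aR,8aR)-5,5,8a-trimethyl-2-oxodecahydronaphthalene-1-carboxylate (mirror image of 6) | C1CC(=O)[C@@H](C(=O)OC)[C@]2(C)CCCC(C)(C)[C@@H]12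
F2 | step 8 | methyl 6α,9α-dihydroxy-4,4,8β,10β-tetramethyl-trans-decalin-9β-carboxylate (C8 epimer of 14) | O[C@H]1C[C@H](C)[C@](O)(C(=O)OC)[C@@]2(C)CCCC(C)(C)[C@H]12
F3 | step 11 | 3-bromo-2-(triisopropylsilyloxy)furan | CC(C)[Si](Oc1occc1Br)(C(C)C)C(C)C
F4 | step 11 | 9β-{2-[2-(triisopropylsilyloxy)furan-3-yl]ethyl}-4,4,8α,10β-tetramethyl-trans-decalin-6α,9α-diol | O[C@H]1C[C@@H](C)[C@](O)(CCc3ccoc3O[Si](C(C)C)(C(C)C)C(C)C)[C@@]2(C)CCCC(C)(C)[C@H]12
F5 | step 7 | methyl 9α-hydroxy-4,4,10β-trimethyl-8-methylidene-6α-(4,4,5,5-tetramethyl-1,3,2-dioxaborolan-2-yl)-trans-decalin-9β-carboxylate | CC3(C)OB(OC3(C)C)[C@H]1CC(=C)[C@](O)(C(=O)OC)[C@@]2(C)CCCC(C)(C)[C@H]12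
F6 | step 9 | 9β-(hydroxymethyl)-4,4,8α,10β-tetramethyl-trans-decalin-6α,9α-diol | O[C@H]1C[C@@H](C)[C@](O)(CO)[C@@]2(C)CCCC(C)(C)[C@H]12
A1 | alternative 1 | 2,6-dimethyl-1,4-benzoquinone | CC1=CC(=O)C=C(C)C1=O
A2 | alternative 1 | 4-methylpenta-1,3-diene | CC(C)=CC=C
A3 | alternative 1 | cis-2,5,5,8a-tetramethyl-4a,5,8,8a-tetrahydronaphthalene-1,4-dione (10β-methyl, 5β-H) | O=C1C=C(C)C(=O)[C@@]2(C)CC=CC(C)(C)[C@@H]12
A4 | alternative 2 | 4-allyl-4,6,6-trimethylbicyclo[3.1.1]heptan-2-one (allyl anti to the gem-dimethyl bridge) | C=CC[C@]1(C)CC(=O)[C@@H]2C[C@H]1C2(C)C
A5 | alternative 2 | 2α-chloro-4,4,10β-trimethyl-trans-decalin-8-one (labdane numbering) | C1CC(=O)C[C@@]2(C)C[C@@H](Cl)CC(C)(C)[C@H]12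
A6 | alternative 3 | ring A keto aldehyde: 3-(tert-butyldimethylsilyloxy)-3-[2-(3-benzyloxypropanoyl)-2,6,6-trimethylcyclohexyl]propanal (C5, C6 and C10 as in A7) | CC(C)(C)[Si](C)(C)O[C@@H](CC=O)[C@H]1C(C)(C)CCC[C@]1(C)C(=O)CCOCc1ccccc1
A7 | alternative 3 | 9β-(2-benzyloxyethyl)-6α-(tert-butyldimethylsilyloxy)-9α-hydroxy-4,4,10β-trimethyl-trans-decalin-8-one (labdane numbering) | CC(C)(C)[Si](C)(C)O[C@H]1CC(=O)[C@](O)(CCOCc2ccccc2)[C@@]2(C)CCCC(C)(C)[C@H]12
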